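**Plan**

- Cuts: the three O–MOM bonds (last step); the C2–H bond (back to the flat flavone); C4a–C4, C4–C3 and O1–C2 of ring C in one operation; and C8–C1'' between ring A and the C10 chain.
- Enabling feature: C4 is a lone carbonyl carbon between C4a of ring A and C3, and O1 sits on C8a next to C4a. Ring C therefore equals a ring A 2-iodophenol plus CO plus the ring B arylacetylene.
- Forward order: the chain is cut out of limonene oxide by ring opening, methylenation and loss of the one surplus terpene carbon as CO2. It is joined to a phloroglucinol-derived aryl iodide by Negishi coupling, and ring A is then iodinated next to the oxygen that becomes O1.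
- Rings A and B are bought as arenes. Ring C is the only ring built, as the pyranone, with ring B and C4 arriving together.
- Stereochemistry: C2'' (R) is C4 of (R)-limonene and is never a reacting centre. C2 (S) comes from ligand-controlled copper hydride addition to C2=C3 of the flavone.

Key step: step 14

Assumption: (S)-DTBM-SEGPHOS is taken to direct hydride to the face of C2 that gives 2S. Should a trial show the opposite sense, its enantiomer is used with no other change.

**Chain (steps 1–4)**

Step 1
Reactants: 1 (4R)-limonene 1,2-oxide (commercial cis/trans mixture)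
Product: 3 (3R)-6-oxo-3-(prop-1-en-2-yl)heptanal, via limonene-1,2-diol 2 (not isolated)
Conditions: H5IO6, THF–H2O, 0 °C to rt
Reagents that add atoms: water, O
Why: Acid-promoted hydrolysis of either epoxide isomer to the 1,2-diol and Malaprade glycol cleavage by the same reagent open the ring only between C1 and C2 of the terpene, the isopropenyl group is inert to periodic acid, and the stereocentre takes no part.

Step 2
Reactants: 3 (3R)-6-oxo-3-(prop-1-en-2-yl)heptanal
Product: 4 (3R)-6-oxo-3-(prop-1-en-2-yl)heptanoic acid
Conditions: NaClO2, NaH2PO4, 2-methyl-2-butene, t-BuOH–H2O, 0 °C to rt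
Reagents that add atoms: sodium chlorite, [Na+].[O-]Cl=O
Why: The Pinnick oxidation turns the aldehyde into the acid at buffered pH without touching the ketone, and the excess 2-methyl-2-butene intercepts the hypochlorous acid before it can reach the isopropenyl group.

Step 3
Reactants: 4 (3R)-6-oxo-3-(prop-1-en-2-yl)heptanoic acid
Product: 5 (3R)-6-methyl-3-(prop-1-en-2-yl)hept-6-enoic acid
Conditions: Ph3PCH3Br, KOt-Bu (excess), THF, 0 °C to rt; then 1 M HCl (work-up)
Reagents that add atoms: methyltriphenylphosphonium bromide, C[P+](c1ccccc1)(c1ccccc1)c1ccccc1.[Br-]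
Why: Wittig methylenation works on the potassium carboxylate, which is inert to the ylide, and the stereocentre is beta to the carboxylate and gamma to the ketone, so the basic medium cannot epimerise it.

Step 4
Reactants: 5 (3R)-6-methyl-3-(prop-1-en-2-yl)hept-6-enoic acid
Product: 7 (3S)-3-(iodomethyl)-2,6-dimethylhepta-1,6-diene, via Barton ester 6 (not isolated)
Conditions: 1-hydroxypyridine-2(1H)-thione, DCC, CH2Cl2, 0 °C, dark; then CHI3, benzene–cyclohexene, tungsten lamp, rt
Reagents that add atoms: iodoform, IC(I)I
Why: The Barton decarboxylative iodination (thiohydroxamate variant of the Hunsdiecker reaction) excises the carbon that the opened terpene carries in excess of C1'': the primary radical left after loss of CO2 takes iodine from iodoform far faster than it can add to either 1,1-disubstituted alkene or suffer vinyl migration, the protocol tolerates alkenes to the point of using cyclohexene as cosolvent, and the adjacent stereocentre is not a radical site (the descriptor changes to S only because CH2I outranks isopropenyl).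

**Ring A (steps 5–10)**

Step 5
Reactants: 8 phloroglucinol
Product: 9 3,5-bis(methoxymethoxy)phenol
Conditions: MOMCl (2 equiv), i-Pr2NEt, CH2Cl2–DMF, 0 °C to rt
Reagents that add atoms: chloromethyl methyl ether, COCCl
Why: Williamson-type O-alkylation with two equivalents of MOMCl is statistical but standard for phloroglucinol, and the mono- and tris-ethers are removed by chromatography and can be recycled.

Step 6
Reactants: 9 3,5-bis(methoxymethoxy)phenol
Product: 10 3,5-bis(methoxymethoxy)phenyl diethylcarbamate
Conditions: NaH, Et2NCOCl, THF, 0 °C to rt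
Reagents that add atoms: diethylcarbamoyl chloride, CCN(CC)C(=O)Cl
Why: O-Carbamoylation of the sodium phenoxide installs the strongest oxygen-based director for ortho-metalation and at the same time marks the oxygen that will become O1.

Step 7
Reactants: 10 3,5-bis(methoxymethoxy)phenyl diethylcarbamate
Product: 12 2-iodo-3,5-bis(methoxymethoxy)phenyl diethylcarbamate, via 2-lithio carbamate 11 (not isolated)
Conditions: s-BuLi, TMEDA, THF, −78 °C; then I2, −78 °C to rt
Reagents that add atoms: iodine, II
Why: Directed ortho-metalation takes place at the C–H flanked by the carbamate and one OMOM group, because the carbamate outranks OMOM as a director and the two act together there, the anionic ortho-Fries shift is frozen at −78 °C, and iodine traps the aryllithium.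

Step 8
Reactants: 7 (3S)-3-(iodomethyl)-2,6-dimethylhepta-1,6-diene; 12 2-iodo-3,5-bis(methoxymethoxy)phenyl diethylcarbamate
Product: 14 2-[(2R)-5-methyl-2-(prop-1-en-2-yl)hex-5-en-1-yl]-3,5-bis(methoxymethoxy)phenyl diethylcarbamate, via alkylzinc iodide 13 (not isolated)
Conditions: 7, Zn dust, LiCl, THF, 40 °C; then 12, Pd(OAc)2 (2 mol %), SPhos (4 mol %), THF, rt to 50 °C
Reagents that add atoms: none
Why: In this Negishi sp3–sp2 cross-coupling LiCl-assisted zinc insertion gives the primary alkylzinc iodide without touching the alkenes, and the bulky electron-rich biarylphosphine favours oxidative addition into the doubly ortho-substituted C–I bond and fast reductive elimination over beta-hydride elimination, so the stereocentre beta to the metal is retained.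

Step 9
Reactants: 14 2-[(2R)-5-methyl-2-(prop-1-en-2-yl)hex-5-en-1-yl]-3,5-bis(methoxymethoxy)phenyl diethylcarbamate
Product: 16 2-iodo-3,5-bis(methoxymethoxy)-6-[(2R)-5-methyl-2-(prop-1-en-2-yl)hex-5-en-1-yl]phenyl diethylcarbamate, via 6-lithio carbamate 15 (not isolated)
Conditions: s-BuLi, TMEDA, THF, −78 °C; then I2, −78 °C to rt
Reagents that add atoms: iodine, II
Why: A second directed ortho-metalation goes to the only remaining C–H next to the carbamate, again reinforced by OMOM and kinetically preferred at −78 °C with s-BuLi/TMEDA over the C–H between the two OMOM groups and over benzylic or allylic C–H bonds, and the iodine quench places the halogen on the future C4a.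

Step 10
Reactants: 16 2-iodo-3,5-bis(methoxymethoxy)-6-[(2R)-5-methyl-2-(prop-1-en-2-yl)hex-5-en-1-yl]phenyl diethylcarbamate
Product: 17 2-iodo-3,5-bis(methoxymethoxy)-6-[(2R)-5-methyl-2-(prop-1-en-2-yl)hex-5-en-1-yl]phenol
Conditions: NaOH, EtOH–H2O, reflux; then aq. NH4Cl
Reagents that add atoms: none
Why: Alkaline hydrolysis of the aryl carbamate (addition–elimination at the carbamoyl carbon) is slow for a doubly ortho-substituted substrate but can be forced, since MOM acetals, the aryl iodide and the isolated alkenes are all inert to hot aqueous-ethanolic hydroxide.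

**Ring B alkyne (steps 11–13)**

Step 11
Reactants: 18 4-iodophenol
Product: 19 1-iodo-4-(methoxymethoxy)benzene
Conditions: MOMCl, i-Pr2NEt, CH2Cl2, 0 °C to rt
Reagents that add atoms: chloromethyl methyl ether, COCCl
Why: Williamson-type O-alkylation of a single unhindered phenol with MOMCl is routine and gives ring B the same protecting group as ring A.

Step 12
Reactants: 19 1-iodo-4-(methoxymethoxy)benzene; 20 trimethylsilylacetylene
Product: 21 {[4-(methoxymethoxy)phenyl]ethynyl}trimethylsilane
Conditions: PdCl2(PPh3)2 (2 mol %), CuI (4 mol %), Et3N, THF, rt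
Reagents that add atoms: none
Why: Sonogashira coupling of an unhindered aryl iodide proceeds at room temperature, and the silyl cap prevents double coupling.

Step 13
Reactants: 21 {[4-(methoxymethoxy)phenyl]ethynyl}trimethylsilane
Product: 22 1-ethynyl-4-(methoxymethoxy)benzene
Conditions: K2CO3 (cat.), MeOH, rt
Reagents that add atoms: none
Why: Base-catalysed methanolysis of the C(sp)–Si bond frees the terminal alkyne and leaves the MOM acetal untouched.

**Union and endgame (steps 14–16)**

Step 14
Reactants: 17 2-iodo-3,5-bis(methoxymethoxy)-6-[(2R)-5-methyl-2-(prop-1-en-2-yl)hex-5-en-1-yl]phenol; 22 1-ethynyl-4-(methoxymethoxy)benzene; 23 carbon monoxide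
Product: 26 5,7-bis(methoxymethoxy)-2-[4-(methoxymethoxy)phenyl]-8-[(2R)-5-methyl-2-(prop-1-en-2-yl)hex-5-en-1-yl]-4H-chromen-4-one, via ynone 24 (not isolated), via enaminone 25 (not isolated)
Conditions: PdCl2(PPh3)2 (5 mol %), CO (20 bar), Et2NH, 120 °C, autoclave
Reagents that add atoms: none
Why: PdCl2(PPh3)2 is reduced in the amine to zerovalent palladium, which inserts into the C4a–I bond of 17; CO insertion gives the aroylpalladium iodide, the amine-deprotonated alkyne 22 takes the place of iodide, and reductive elimination delivers ynone 24 with the new C4a–C4 and C4–C3 bonds. Diethylamine then adds to C2 of 24 to give enaminone 25, and the free C8a phenol attacks the same carbon and expels the amine, which forms O1–C2. The closest known reaction type is the palladium-catalysed carbonylative Sonogashira coupling–cyclisation of 2-iodophenols with terminal arylacetylenes in secondary amines, an established flavone synthesis. Ring C closes in the 6-endo mode (formally 6-endo-dig on 24, in practice an addition–elimination on 25), and no stereocentre is created, C2'' being a remote spectator. The step needs 6-endo and not 5-exo closure, which the enaminone secures by making C2 the only electrophilic carbon; CO uptake ahead of direct alkynylation, which the CO pressure and the absence of copper secure; and closure through O1 and not O5, which the MOM ether on O5 secures, so that only the 8-alkyl isomer can form. The two chain alkenes are 1,1-disubstituted and hang from C8, meta to C4a, out of reach of the aroylpalladium centre.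

Step 15
Reactants: 26 5,7-bis(methoxymethoxy)-2-[4-(methoxymethoxy)phenyl]-8-[(2R)-5-methyl-2-(prop-1-en-2-yl)hex-5-en-1-yl]-4H-chromen-4-one
Product: 28 (2S)-5,7-bis(methoxymethoxy)-2-[4-(methoxymethoxy)phenyl]-8-[(2R)-5-methyl-2-(prop-1-en-2-yl)hex-5-en-1-yl]chroman-4-one, via silyl enol ether 27 (not isolated)
Conditions: Cu(OAc)2 (5 mol %), (S)-DTBM-SEGPHOS (5.5 mol %), (EtO)2MeSiH, toluene, 0 °C to rt; then AcOH, THF–H2O, 0 °C
Reagents that add atoms: none
Why: Proposed new method: the ligated copper hydride formed from Cu(OAc)2 and the silane should deliver hydride to C2 of the C2=C3–C4=O unit from the face left open by the chiral bisphosphine, which sets 2S under catalyst control (C2'' is too remote to matter), and the copper enolate then undergoes sigma-bond metathesis with the silane to give silyl enol ether 27, which shields C4 from 1,2-reduction and cannot ring-open by E1cB, so the new centre is kept until the mild acidic hydrolysis; the closest known reaction type is the asymmetric copper hydride conjugate reduction of beta,beta-disubstituted cyclic enones and of 2-substituted chromones, the new element being the less electrophilic 2-aryl-5,7-dioxygenated chromone, while the unactivated chain alkenes are hydrocuprated only on heating.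

Step 16
Reactants: 28 (2S)-5,7-bis(methoxymethoxy)-2-[4-(methoxymethoxy)phenyl]-8-[(2R)-5-methyl-2-(prop-1-en-2-yl)hex-5-en-1-yl]chroman-4-one
Product: 29 remangiflavanone A
Conditions: 3 M aq. HCl, MeOH, 45 °C
Reagents that add atoms: none
Why: Acid-catalysed acetal exchange with methanol removes the three aryl MOM groups under conditions long used for prenylated flavanones, where oxocarbenium formation from the acetals outruns protonation of the 1,1-disubstituted alkenes, and acid does not open ring C, so C2 keeps its configuration.

**Compound list**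

1 | (4R)-limonene 1,2-oxide, cis/trans mixture at C1/C2 | CC12OC1C[C@@H](CC2)C(C)=C | starting material
2 | (4R)-p-menth-8-ene-1,2-diol (limonene-1,2-diol) | CC1(O)C(O)C[C@@H](CC1)C(C)=C | intermediate
3 | (3R)-6-oxo-3-(prop-1-en-2-yl)heptanal | CC(=O)CC[C@H](CC=O)C(=C)C | intermediate
4 | (3R)-6-oxo-3-(prop-1-en-2-yl)heptanoic acid | CC(=O)CC[C@H](CC(=O)O)C(=C)C | intermediate
5 | (3R)-6-methyl-3-(prop-1-en-2-yl)hept-6-enoic acid | C=C(C)CC[C@H](CC(=O)O)C(=C)C | intermediate
6 | 2-thioxopyridin-1(2H)-yl (3R)-6-methyl-3-(prop-1-en-2-yl)hept-6-enoate (Barton ester) | C=C(C)CC[C@H](CC(=O)ON1C=CC=CC1=S)C(=C)C | intermediate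
7 | (3S)-3-(iodomethyl)-2,6-dimethylhepta-1,6-diene | C=C(C)CC[C@H](CI)C(=C)C | intermediate
8 | phloroglucinol | Oc1cc(O)cc(O)c1 | starting material
9 | 3,5-bis(methoxymethoxy)phenol | COCOc1cc(O)cc(OCOC)c1 | intermediate
10 | 3,5-bis(methoxymethoxy)phenyl diethylcarbamate | CCN(CC)C(=O)Oc1cc(OCOC)cc(OCOC)c1 | intermediate
11 | 2-lithio-3,5-bis(methoxymethoxy)phenyl diethylcarbamate | CCN(CC)C(=O)Oc1cc(OCOC)cc(OCOC)c1[Li] | intermediate
12 | 2-iodo-3,5-bis(methoxymethoxy)phenyl diethylcarbamate | CCN(CC)C(=O)Oc1cc(OCOC)cc(OCOC)c1I | intermediate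
13 | [(2S)-5-methyl-2-(prop-1-en-2-yl)hex-5-en-1-yl]zinc iodide | C=C(C)CC[C@H](C[Zn]I)C(=C)C | intermediate
14 | 2-[(2R)-5-methyl-2-(prop-1-en-2-yl)hex-5-en-1-yl]-3,5-bis(methoxymethoxy)phenyl diethylcarbamate | C=C(C)CC[C@H](Cc1c(OC(=O)N(CC)CC)cc(OCOC)cc1OCOC)C(=C)C | intermediate
15 | 6-lithio derivative of 14 (lithium between carbamate and OMOM) | C=C(C)CC[C@H](Cc1c(OC(=O)N(CC)CC)c([Li])c(OCOC)cc1OCOC)C(=C)C | intermediate
16 | 2-iodo-3,5-bis(methoxymethoxy)-6-[(2R)-5-methyl-2-(prop-1-en-2-yl)hex-5-en-1-yl]phenyl diethylcarbamate | C=C(C)CC[C@H](Cc1c(OC(=O)N(CC)CC)c(I)c(OCOC)cc1OCOC)C(=C)C | intermediate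
17 | 2-iodo-3,5-bis(methoxymethoxy)-6-[(2R)-5-methyl-2-(prop-1-en-2-yl)hex-5-en-1-yl]phenol | C=C(C)CC[C@H](Cc1c(O)c(I)c(OCOC)cc1OCOC)C(=C)C | intermediate
18 | 4-iodophenol | Oc1ccc(I)cc1 | starting material
19 | 1-iodo-4-(methoxymethoxy)benzene | COCOc1ccc(I)cc1 | intermediate
20 | trimethylsilylacetylene | C#C[Si](C)(C)C | starting material
21 | {[4-(methoxymethoxy)phenyl]ethynyl}trimethylsilane | COCOc1ccc(C#C[Si](C)(C)C)cc1 | intermediate
22 | 1-ethynyl-4-(methoxymethoxy)benzene | C#Cc1ccc(OCOC)cc1 | intermediate
23 | carbon monoxide | [C-]#[O+] | starting material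
24 | 1-{2-hydroxy-4,6-bis(methoxymethoxy)-3-[(2R)-5-methyl-2-(prop-1-en-2-yl)hex-5-en-1-yl]phenyl}-3-[4-(methoxymethoxy)phenyl]prop-2-yn-1-one (ynone) | C=C(C)CC[C@H](Cc1c(O)c(C(=O)C#Cc2ccc(OCOC)cc2)c(OCOC)cc1OCOC)C(=C)C | intermediate
25 | 3-(diethylamino) enone formed from 24 and diethylamine (enaminone, alkene geometry open) | C=C(C)CC[C@H](Cc1c(O)c(C(=O)C=C(N(CC)CC)c2ccc(OCOC)cc2)c(OCOC)cc1OCOC)C(=C)C | intermediate
26 | 5,7-bis(methoxymethoxy)-2-[4-(methoxymethoxy)phenyl]-8-[(2R)-5-methyl-2-(prop-1-en-2-yl)hex-5-en-1-yl]-4H-chromen-4-one (flavone) | C=C(C)CC[C@H](Cc1c(OCOC)cc(OCOC)c2c1oc(-c1ccc(OCOC)cc1)cc2=O)C(=C)C | intermediate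
27 | (2S)-4-{[diethoxy(methyl)silyl]oxy}-5,7-bis(methoxymethoxy)-2-[4-(methoxymethoxy)phenyl]-8-[(2R)-5-methyl-2-(prop-1-en-2-yl)hex-5-en-1-yl]-2H-chromene | C=C(C)CC[C@H](Cc1c(OCOC)cc(OCOC)c2c1O[C@H](c1ccc(OCOC)cc1)C=C2O[Si](C)(OCC)OCC)C(=C)C | intermediate
28 | (2S)-5,7-bis(methoxymethoxy)-2-[4-(methoxymethoxy)phenyl]-8-[(2R)-5-methyl-2-(prop-1-en-2-yl)hex-5-en-1-yl]chroman-4-one | C=C(C)CC[C@H](Cc1c(OCOC)cc(OCOC)c2c1O[C@H](c1ccc(OCOC)cc1)CC2=O)C(=C)C | intermediate
29 | remangiflavanone A, (2S)-5,7-dihydroxy-2-(4-hydroxyphenyl)-8-[(2R)-5-methyl-2-(prop-1-en-2-yl)hex-5-en-1-yl]chroman-4-one | C=C(C)CC[C@H](Cc1c(O)cc(O)c2c1O[C@H](c1ccc(O)cc1)CC2=O)C(=C)C | target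

**Step count**

Total step count: 16.
Longest linear sequence: 10 steps (steps 1–4, 8–10 and 14–16, from limonene oxide 1).

**Steps most likely to fail**

**1. Step 15.**
- Hydride transfer to the electron-rich vinylogous ester may be too slow.
- Forcing may bring hydrocupration of the chain alkenes.
- Facial selectivity may be poor, or ring opening at the enolate stage may erode C2.

Fallback: C2 is set by C–C instead of C–H bond formation, with known chemistry.
- Setting out from iodophenol 17, the carbonylative annulation of step 14 is run with trimethylsilylacetylene 20 and CO 23 in place of 22. The silyl group is lost to the amine during enaminone formation, which should give 5,7-bis(methoxymethoxy)-8-alkylchromone F1.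
- Rhodium-catalysed asymmetric 1,4-addition (Hayashi–Miyaura reaction) of commercial 4-(methoxymethoxy)phenylboronic acid to F1 follows. It uses [Rh(OH)(cod)]2 and an electron-poor atropisomeric bisphosphine of the sense that leads to 2S, in toluene–water at rt. This is an established entry to 5,7-dioxygenated flavanones.
- It brings in ring B and C2 together and returns to the route at 28.

**2. Step 14.**
- Oxidative addition into the hindered, electron-rich C4a–I bond may be slow.
- The aroylpalladium species may be intercepted by diethylamine (aminocarbonylation).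
- Alkynylation may occur without CO uptake, or closure may be 5-exo.

Fallback: the same three bonds are made one after another without palladium or CO.
- Alkyne 22 is deprotonated (n-BuLi, THF, −78 °C) and formylated with DMF to 3-[4-(methoxymethoxy)phenyl]prop-2-ynal F2.
- Iodophenol 17 is treated with n-BuLi (2.2 equiv, THF, −78 °C). Deprotonation and iodine–lithium exchange give the O,C-dilithio species F3, which adds to F2 to give the propargylic alcohol F4 (both carbinol epimers).
- MnO2 in CH2Cl2 oxidises F4 to ynone 24, now isolated. Warming 24 with diethylamine in ethanol leads through enaminone 25 to flavone 26, where the route is rejoined.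

**3. Step 10.**
- Attack of hydroxide on a carbamoyl carbon shielded by two ortho substituents and the diethylamino group may be too slow.
- Long heating in alkaline ethanol may bring reductive loss of iodine.

Fallback: the carbamate is removed by hydride while tin holds the place of iodine.
- Setting out from 14, lithiation as in step 9 gives 15, which is quenched with Me3SnCl to the arylstannane carbamate F5.
- LiAlH4 in refluxing THF leaves the C–Sn bond, the MOM acetals and the alkenes alone. It cleaves the carbamate reductively to the stannyl phenol F6.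
- Ipso-iododestannylation with I2 (1 equiv, CH2Cl2, 0 °C) gives 17, where the route is rejoined.

**Further compounds**

F1 | step 15 | 5,7-bis(methoxymethoxy)-8-[(2R)-5-methyl-2-(prop-1-en-2-yl)hex-5-en-1-yl]-4H-chromen-4-one | C=C(C)CC[C@H](Cc1c(OCOC)cc(OCOC)c2c1occc2=O)C(=C)C
F2 | step 14 | 3-[4-(methoxymethoxy)phenyl]prop-2-ynal | O=CC#Cc1ccc(OCOC)cc1
F3 | step 14 | lithium 2-lithio-3,5-bis(methoxymethoxy)-6-[(2R)-5-methyl-2-(prop-1-en-2-yl)hex-5-en-1-yl]phenoxide | C=C(C)CC[C@H](Cc1c(O[Li])c([Li])c(OCOC)cc1OCOC)C(=C)C
F4 | step 14 | 2-{1-hydroxy-3-[4-(methoxymethoxy)phenyl]prop-2-yn-1-yl}-3,5-bis(methoxymethoxy)-6-[(2R)-5-methyl-2-(prop-1-en-2-yl)hex-5-en-1-yl]phenol, both carbinol epimers | C=C(C)CC[C@H](Cc1c(O)c(C(O)C#Cc2ccc(OCOC)cc2)c(OCOC)cc1OCOC)C(=C)C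
F5 | step 10 | 3,5-bis(methoxymethoxy)-2-[(2R)-5-methyl-2-(prop-1-en-2-yl)hex-5-en-1-yl]-6-(trimethylstannyl)phenyl diethylcarbamate | C=C(C)CC[C@H](Cc1c(OC(=O)N(CC)CC)c([Sn](C)(C)C)c(OCOC)cc1OCOC)C(=C)C
F6 | step 10 | 3,5-bis(methoxymethoxy)-2-[(2R)-5-methyl-2-(prop-1-en-2-yl)hex-5-en-1-yl]-6-(trimethylstannyl)phenol | C=C(C)CC[C@H](Cc1c(O)c([Sn](C)(C)C)c(OCOC)cc1OCOC)C(=C)C
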